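The numbers in the tables were computed on assumed constants; scatter was added.

At early times a run shows its rate with the least reckoning, so I began from the first readings.

| setting | north-east | north | north-west | west | south-east |
|---|---|---|---|---|---|
| starting material | 200 mM | 400 mM | 200 mM | 200 mM | 200 mM |
| coupling partner | 500 mM | 500 mM | 750 mM | 500 mM | 1000 mM |
| target |  |  |  | 100 mM |  |
| time |  |  |  |  | 27 min |

| run | time / min | [target] / mM |
|---|---|---|
| north-east run | 0.97 | 21.6 |
| north-east run | 2.9 | 55.6 |
| north-east run | 5.6 | 92.7 |
| north-east run | 8.9 | 123.1 |
| north-east run | 13 | 146.7 |
| north-east run | 17 | 161.9 |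
| north-east run | 22 | 173.3 |
| north-east run | 27 | 181.9 |
| north run | 0.97 | 39.8 |
| north run | 2.9 | 100.8 |
| north run | 5.6 | 163.1 |
| north run | 8.9 | 213.4 |
| north run | 13 | 255.5 |
| north run | 17 | 284.1 |
| north run | 22 | 306.7 |
| north run | 27 | 320.9 |
| north-west run | 0.97 | 27.6 |
| north-west run | 2.9 | 70.4 |
| north-west run | 5.6 | 112.4 |
| north-west run | 8.9 | 143.3 |
| north-west run | 13 | 167.0 |
| north-west run | 17 | 181.1 |
| north-west run | 22 | 188.1 |
| north-west run | 27 | 193.1 |
| west run | 0.97 | 121.5 |
| west run | 2.9 | 156.8 |
| west run | 5.6 | 191.3 |
| west run | 8.9 | 222.2 |
| west run | 13 | 247.8 |
| west run | 17 | 261.6 |
| west run | 22 | 275.4 |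
| west run | 27 | 280.8 |

(scatter of a reading: 0.6 mM)

- Overall: starting material + coupling partner -> target.
- Constant volume, constant temperature.
- Bound and free are read together.
- An order is taken over about fifteen percent of the charge, up and down.

- the exponent of [starting material] in the starting rate at the charge of the north-east run (at the point where two percent of the starting material have become target) (one fixed amount of target, the same in the runs compared)
- the exponent of [coupling partner] in the starting rate at the charge of the north-east run (at the point where two percent of the starting material have become target)
- target in the south-east run at 27 min, as a share of the starting material charged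

I used one quantity, the pace: the logarithm of charged over unconverted starting material, divided by time. It is a pseudo-first-order constant, with the coupling partner in excess.

pace = ln[c(starting material, charged) / (c(starting material, charged) − c(target made))] / t

The north-east run gave 0.118 min⁻¹ at its first reading, and this north-east pace was my base. The scatter is 2.78% of that reading, so orders read from it are good to about 0.1.

First I took the main step by itself, with order one in each reactant. The pace then follows c(coupling partner) and ignores c(starting material). The south-east run has twice the partner:

pace = 0.236 min⁻¹, target = 99.8%

Next I put in the orders as read. The north-west run gave 0.153 min⁻¹ and the north run 0.108 min⁻¹. So the partner's order was 0.646, below the order of one that I had assumed for the main step, and the starting material's was 0.875.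

pace = 0.184 min⁻¹, target = 99.3%

Then I tested added target. The west run, counting target made, gave 0.117 min⁻¹, so the north-east pace stood unchanged.

Last came the late slowing. Over its whole 27 min, the north-west run kept a pace of 0.125 min⁻¹, lower than at its start, a factor of 0.815. I applied that factor to the south-east run:

pace = 0.150 min⁻¹, target = 98.3%

The forecast, a little above my two orders, gave 0.9 (0.8 to 0.98), 0.68 (0.58 to 0.8) and 98.5% (97.3% to 99.4%), holding that “target neither inhibits nor accelerates”.

The simulation gave 0.93, 0.71 and 98.0%.

    starting material + coupling partner → target + by-product (0.4056 M⁻¹ min⁻¹)
    2 starting material → homo dimer (0.03978 M⁻¹ min⁻¹)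
    starting material + coupling partner ⇌ idle substrate-reagent adduct, settled at all times (1.110 M⁻¹)

That yield means a mean south-east pace of 0.145 min⁻¹, against my 0.150 min⁻¹. The partner's order fell below one through the idle substrate-reagent adduct: at the north-east charge it is 0.71 with that adduct and 1.0 without it. The north-east pace also carried over to the west run, where it put a quarter of the starting material at 2.44 min, and the west run took 2.50 min.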